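Read target against isomer of the product in the two earlier runs first; this meeting turned on that ratio in one new flask.

the same everywhere: free catalyst 3.8 mM
- ochre: starting material 1.1 M; other conformer 0.20 M; run made earlier
- blue: starting material 1.8 M; other conformer 0.20 M; run made earlier
- flask: starting material 0.80 M; other conformer 0.200 M; time 30 h

| run | time / h | target / % | isomer of the product / % | starting material / % |
|---|---|---|---|---|
| ochre | 2.00 | 24.7 | 38.4 | 28.0 |
| ochre | 3.00 | 26.4 | 42.4 | 22.5 |
| ochre | 4.00 | 28.5 | 44.1 | 20.6 |
| ochre | 6.00 | 28.9 | 45.3 | 18.6 |
| ochre | 10.0 | 28.7 | 46.0 | 18.6 |
| ochre | 15.0 | 28.9 | 45.9 | 18.3 |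
| ochre | 25.0 | 28.9 | 45.7 | 18.3 |
| blue | 2.00 | 24.1 | 37.3 | 27.6 |
| blue | 3.00 | 25.4 | 41.2 | 23.1 |
| blue | 4.00 | 29.4 | 44.5 | 20.8 |
| blue | 6.00 | 29.1 | 44.7 | 18.4 |
| blue | 10.0 | 29.6 | 45.7 | 19.5 |
| blue | 15.0 | 29.3 | 45.2 | 18.5 |
| blue | 25.0 | 29.1 | 45.8 | 18.1 |

(standard deviation of a reading: 0.5 percentage points)

- steps thought possible: starting material <-> other conformer; starting material + free catalyst -> free catalyst + target; free catalyst -> spent catalyst; free catalyst + other conformer -> free catalyst + isomer of the product

- ratio of target to isomer of the product at 4.0 min
- ratio of target to isomer of the product at 80 min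
- ratio of target to isomer of the product at 30 h
- which of target and isomer of the product there is more of at 30 h

Present were the forecaster and the minute-taker, who writes this. Both agreed that the target readings of the ochre and blue runs stay within 0.5 percentage points of one level from 6.00 h to 25.0 h, and both expected the new flask to stand on such a plateau at 30 h.

The minute-taker took the last readings of both runs together and read 0.634: the product split, the amount of target made per amount of isomer of the product, the usual term being the Curtin–Hammett ratio. The minute-taker argued that if starting material and other conformer exchange quickly, c(other conformer) over c(starting material) is nearly constant and can be frozen, and the split is then frozen with it. As evidence, the other conformer was 15.4% of the ochre charge and 10.0% of the blue charge, yet the ratio at 2.00 h read 0.643 and 0.646. The minute-taker therefore committed to the split at all three asked times, with isomer of the product ahead.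

The minute-taker noted that 2.00 h lies long after 4.0 min, so those readings do not show the first minutes. The new flask is charged with 20.0% other conformer, which the forecaster put “below equilibrium, so early product is richer in target”. The forecast gave 0.78 at 4.0 min, 0.63 at 80 min and 0.62 at 30 h, with isomer of the product ahead. The two reckonings parted at 4.0 min.

The flask gives 0.654 at 4.0 min, 0.641 at 80 min and 0.640 at 30 h, with isomer of the product ahead at 45.7%.

    starting material ⇌ other conformer (K = 0.370, k = 0.0200 s⁻¹)
    starting material + free catalyst → free catalyst + target (k = 0.0330 M⁻¹ s⁻¹)
    free catalyst → spent catalyst (k = 1.70 × 10⁻⁴ s⁻¹)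
    free catalyst + other conformer → free catalyst + isomer of the product (k = 0.140 M⁻¹ s⁻¹)

The split of 0.634 times that amount of isomer of the product makes 29.0% of target, and the flask holds 29.2%. In the flask at 0.681 h, the forward rate alone of the change into other conformer uses starting material 240 times as fast as the catalysed step to target. The same flask charged with 9.5 × 10⁻⁴ M of free catalyst ends with 17.8% of isomer of the product; the split turns that into 11.3% of target, and that flask holds 11.4%.

(The data are calculated for an exercise, noise included.)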